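## Retrosynthetic overview

1. The bicyclo[3.3.1]nonane core is closed last by the C1–C8 bond: the tertiary C8 cation adds to the C1 enol carbon of a dearomatized acylphloroglucinol, as in the biosynthetic ring closure. The cation is released at one site only by ionizing a fused 2,2-dimethylpyran (O→C shift), so the acid-labile side-chain alkenes never meet a protic acid.
2. The pyran-fused cyclohexadienone comes from dearomative C-alkylation at C4a of an 8-iodochroman with the (S)-side-chain triflate, then Stille prenylation at the iodide. The pyran ring steers the electrophile trans to the C3 prenyl, which becomes the required C7 configuration (prenyl syn to the acylated bridge).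
3. The chroman comes from a silyl-protected 2,4,6-trihydroxybenzophenone and (S)-lavandulyl triflate: C-alkylation, then acid hydroalkoxylation onto the para oxygen.
4. Both chiral C10 units come from one Evans N-(3-methylbut-2-enoyl)oxazolidinone by deconjugative alkylation; the benzophenone comes from phloroglucinol and a nitrile (Hoesch).
5. Ring order: benzene ring (bought) → pyran ring → dearomatization → carbocyclic C6–C7–C8 bridge closed onto C1 as the pyran opens.

Assumption: the target is taken as the enol tautomer drawn (the enol tautomers of the 2,4-dione equilibrate), and 1, 2, 4, 7, 11, 13 and 22 are bought.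

Abbreviations: Ar = 3,4-bis(triisopropylsilyloxy)phenyl; prenyl = 3-methylbut-2-en-1-yl. Atom map for steps 8–12: chroman C2, C3, C4, C4a, C8, C8a become target C8, C7, C6, C5, C1, C9.

## Route

Step 1
Reactants: 1 (S)-4-benzyloxazolidin-2-one; 2 3-methylbut-2-enoyl chloride
Product: 3 (S)-4-benzyl-3-(3-methylbut-2-enoyl)oxazolidin-2-one
Conditions: n-BuLi, THF, −78 °C; then 2, −78 to 0 °C
Reagents that add atoms: none
Why: N-acylation of the lithiated oxazolidinone (loading of the Evans auxiliary); no stereocentre is formed.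

Step 2
Reactants: 3 (S)-4-benzyl-3-(3-methylbut-2-enoyl)oxazolidin-2-one; 4 1-bromo-3-methylbut-2-ene
Product: 5 (S)-4-benzyl-3-[(2S)-5-methyl-2-(prop-1-en-2-yl)hex-4-enoyl]oxazolidin-2-one
Conditions: NaN(SiMe3)2, THF, −78 °C; 4, −78 to −40 °C
Reagents that add atoms: none
Why: Evans asymmetric alkylation of the chelated sodium dienolate (γ-deprotonation, α-alkylation with deconjugation), in which the bromide enters on the face opposite the benzyl group and sets the (2S) centre that becomes C7 of the target.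

Step 3
Reactants: 5 (S)-4-benzyl-3-[(2S)-5-methyl-2-(prop-1-en-2-yl)hex-4-enoyl]oxazolidin-2-one
Product: 6 (2S)-5-methyl-2-(prop-1-en-2-yl)hex-4-en-1-ol [(S)-lavandulol]
Conditions: LiBH4, H2O (1 equiv), Et2O, 0 °C
Reagents that add atoms: none
Why: Reductive cleavage of the N-acyloxazolidinone by borohydride gives the primary alcohol without touching the α-stereocentre and returns the auxiliary.

Step 4
Reactants: 3 (S)-4-benzyl-3-(3-methylbut-2-enoyl)oxazolidin-2-one; 7 3-methylbut-3-en-1-ol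
Product: 9 (S)-4-benzyl-3-[(2S)-5-methyl-2-(prop-1-en-2-yl)hex-5-enoyl]oxazolidin-2-one, via isopentenyl triflate 8 (not isolated)
Conditions: 7, Tf2O, 2,6-lutidine, pentane–CH2Cl2, −78 °C, cold filtration; filtrate added to 3, NaN(SiMe3)2, THF, −78 to −30 °C
Reagents that add atoms: none
Why: The same Evans deconjugative α-alkylation, now with an unactivated primary triflate, again anti to the benzyl group, sets the (2S) centre that becomes the side-chain stereocentre of the target.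

Step 5
Reactants: 9 (S)-4-benzyl-3-[(2S)-5-methyl-2-(prop-1-en-2-yl)hex-5-enoyl]oxazolidin-2-one
Product: 10 (2S)-5-methyl-2-(prop-1-en-2-yl)hex-5-en-1-ol
Conditions: LiBH4, H2O (1 equiv), Et2O, 0 °C
Reagents that add atoms: none
Why: Reductive auxiliary cleavage as in step 3; the stereocentre is not involved.

Step 6
Reactants: 11 3,4-dihydroxybenzonitrile
Product: 12 3,4-bis(triisopropylsilyloxy)benzonitrile
Conditions: i-Pr3SiCl (2.3 equiv), imidazole, DMF, 23 °C
Reagents that add atoms: chlorotriisopropylsilane, CC(C)[Si](Cl)(C(C)C)C(C)C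
Why: Imidazole-mediated silylation of both catechol hydroxyls; the bulky silyl ethers survive amide bases, anhydrous acid and silyl triflate and leave with fluoride at the end.

Step 7
Reactants: 12 3,4-bis(triisopropylsilyloxy)benzonitrile; 13 phloroglucinol
Product: 15 (2,4,6-trihydroxyphenyl)(Ar)methanone, via ketiminium chloride 14 (not isolated)
Conditions: ZnCl2, HCl (g), Et2O, 0 °C; then H2O, 50 °C
Reagents that add atoms: water, O
Why: Hoesch acylation of the electron-rich phloroglucinol by the nitrile gives the ketiminium salt, which water hydrolyses to the aryl ketone; no stereocentre is formed.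

Step 8
Reactants: 15 (2,4,6-trihydroxyphenyl)(Ar)methanone; 6 (2S)-5-methyl-2-(prop-1-en-2-yl)hex-4-en-1-ol
Product: 18 (3R)-6-(ArCO)-5,7-dihydroxy-2,2-dimethyl-3-prenylchroman, via lavandulyl triflate 16 (not isolated), via C-lavandulyl benzophenone 17 (not isolated)
Conditions: 6, Tf2O, 2,6-lutidine, pentane–CH2Cl2, −78 °C, cold filtration; filtrate added to 15 (2 equiv), LiN(SiMe3)2 (2.1 equiv per 15), THF, −78 to 0 °C; crude, p-TsOH·H2O (10 mol %), CH2Cl2, 23 °C
Reagents that add atoms: none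
Why: C-alkylation of the lithium phloroglucinolate at a free ring carbon (excess 15 limits dialkylation) is followed by acid-catalysed Markovnikov hydroalkoxylation of the isopropenyl group by the para oxygen, the ortho hydroxyl being chelated to the ketone and crowded by the aroyl group; C3 is carried over unchanged from 6.

Step 9
Reactants: 18 (3R)-6-(ArCO)-5,7-dihydroxy-2,2-dimethyl-3-prenylchroman
Product: 19 (3R)-6-(ArCO)-5,7-dihydroxy-8-iodo-2,2-dimethyl-3-prenylchroman
Conditions: N-iodosuccinimide (1.0 equiv), CH2Cl2, −40 °C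
Reagents that add atoms: N-iodosuccinimide, O=C1CCC(=O)N1I
Why: Electrophilic aromatic iodination at the only free, triply activated ring carbon is far faster than attack on the trisubstituted alkene; the iodide blocks C8 for the next step and is the handle for the later prenyl coupling.

Step 10
Reactants: 19 (3R)-6-(ArCO)-5,7-dihydroxy-8-iodo-2,2-dimethyl-3-prenylchroman; 10 (2S)-5-methyl-2-(prop-1-en-2-yl)hex-5-en-1-ol
Product: 21 (3R,4aS)-6-(ArCO)-7-hydroxy-8-iodo-2,2-dimethyl-4a-[(2R)-5-methyl-2-(prop-1-en-2-yl)hex-5-en-1-yl]-3-prenyl-3,4-dihydro-2H-chromen-5(4aH)-one, via side-chain triflate 20 (not isolated)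
Conditions: 10, Tf2O, 2,6-lutidine, pentane–CH2Cl2, −78 °C, cold filtration; filtrate added to 19, LiN(SiMe3)2 (2.2 equiv), toluene–THF 10:1, −78 to −10 °C
Reagents that add atoms: none
Why: Alkylative dearomatization of the lithium phenoxide, in which C4a is the only carbon nucleophile left (C8 carries iodine, C6 the aroyl group, both oxygens are hindered); the triflate enters axially on the pyran half-chair, anti to the pseudo-equatorial C3 prenyl (the boat-like alternative meets the axial C2 methyl), and so sets C4a (S) trans to C3.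

Step 11
Reactants: 21 (3R,4aS)-6-(ArCO)-7-hydroxy-8-iodo-2,2-dimethyl-4a-[(2R)-5-methyl-2-(prop-1-en-2-yl)hex-5-en-1-yl]-3-prenyl-3,4-dihydro-2H-chromen-5(4aH)-one; 22 tributyl(3-methylbut-2-en-1-yl)stannane
Product: 23 (3R,4aS)-6-(ArCO)-7-hydroxy-2,2-dimethyl-4a-[(2R)-5-methyl-2-(prop-1-en-2-yl)hex-5-en-1-yl]-3,8-diprenyl-3,4-dihydro-2H-chromen-5(4aH)-one
Conditions: Pd(PPh3)4 (10 mol %), CuI (20 mol %), DMF, 40 °C
Reagents that add atoms: none
Why: Stille cross-coupling of the α-iodo enone with the allylic stannane, where reductive elimination at the unsubstituted allyl terminus gives the linear prenyl group; no stereocentre is touched.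

Step 12
Reactants: 23 (3R,4aS)-6-(ArCO)-7-hydroxy-2,2-dimethyl-4a-[(2R)-5-methyl-2-(prop-1-en-2-yl)hex-5-en-1-yl]-3,8-diprenyl-3,4-dihydro-2H-chromen-5(4aH)-one
Product: 26 (1R,5R,7R)-3-(ArCO)-4-hydroxy-8,8-dimethyl-5-[(2R)-5-methyl-2-(prop-1-en-2-yl)hex-5-en-1-yl]-1,7-diprenylbicyclo[3.3.1]non-3-ene-2,9-dione, via silyl dienol ether 24 (not isolated), via silyl enol ether 25 (not isolated)
Conditions: Me3SiOTf (2.5 equiv), 2,6-di-tert-butyl-4-methylpyridine (3 equiv), CH2Cl2, −78 to −20 °C; then aq. NaHCO3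
Reagents that add atoms: none
Why: Proposed new method: O-silylation gives diene 24, silyl activation of the C5 carbonyl then ionizes the tertiary pyran C2–O1 bond (as in silyl triflate cleavage of tert-butyl ethers and esters), and the tethered tertiary cation, the C8 cation of the biosynthetic closure, is captured in the ion pair by the silyl enol ether carbon C8 (target C1) on the face already carrying C4, through a boat-like closure made easy by the sp2 C9, so that C1 (R) is fixed by the tether, C5 and C7 are untouched and the prenyl group ends syn to the dione bridge; the closest known reactions are the Petasis–Ferrier O→C rearrangement, the O→C glycoside rearrangement and Reetz tert-alkylation of silyl enol ethers, and the hindered pyridine only traps protons, so the 1,1-disubstituted alkenes are never protonated.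

Step 13
Reactants: 26 (1R,5R,7R)-3-(ArCO)-4-hydroxy-8,8-dimethyl-5-[(2R)-5-methyl-2-(prop-1-en-2-yl)hex-5-en-1-yl]-1,7-diprenylbicyclo[3.3.1]non-3-ene-2,9-dione
Product: 27 (1R,5R,7R)-3-(3,4-dihydroxybenzoyl)-4-hydroxy-8,8-dimethyl-5-[(2R)-5-methyl-2-(prop-1-en-2-yl)hex-5-en-1-yl]-1,7-diprenylbicyclo[3.3.1]non-3-ene-2,9-dione
Conditions: Bu4NF (2.5 equiv), AcOH (3 equiv), THF, 0 °C
Reagents that add atoms: none
Why: Fluoride-mediated cleavage of the two aryl silyl ethers under acetic acid buffering avoids base-promoted catechol oxidation and acid-promoted cyclization of the isopropenyl side chain; no stereocentre is affected.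

## Compound list

1 | (S)-4-benzyloxazolidin-2-one | O=C1N[C@@H](Cc2ccccc2)CO1 | starting material
2 | 3-methylbut-2-enoyl chloride | CC(C)=CC(=O)Cl | starting material
3 | (S)-4-benzyl-3-(3-methylbut-2-enoyl)oxazolidin-2-one | CC(C)=CC(=O)N1C(=O)OC[C@@H]1Cc1ccccc1 | intermediate
4 | 1-bromo-3-methylbut-2-ene | CC(C)=CCBr | starting material
5 | (S)-4-benzyl-3-[(2S)-5-methyl-2-(prop-1-en-2-yl)hex-4-enoyl]oxazolidin-2-one | CC(C)=CC[C@@H](C(C)=C)C(=O)N1C(=O)OC[C@@H]1Cc1ccccc1 | intermediate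
6 | (2S)-5-methyl-2-(prop-1-en-2-yl)hex-4-en-1-ol | CC(C)=CC[C@H](CO)C(C)=C | intermediate
7 | 3-methylbut-3-en-1-ol | C=C(C)CCO | starting material
8 | 3-methylbut-3-en-1-yl trifluoromethanesulfonate | C=C(C)CCOS(=O)(=O)C(F)(F)F | intermediate
9 | (S)-4-benzyl-3-[(2S)-5-methyl-2-(prop-1-en-2-yl)hex-5-enoyl]oxazolidin-2-one | C=C(C)CC[C@@H](C(C)=C)C(=O)N1C(=O)OC[C@@H]1Cc1ccccc1 | intermediate
10 | (2S)-5-methyl-2-(prop-1-en-2-yl)hex-5-en-1-ol | C=C(C)CC[C@H](CO)C(C)=C | intermediate
11 | 3,4-dihydroxybenzonitrile | N#Cc1ccc(O)c(O)c1 | starting material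
12 | 3,4-bis(triisopropylsilyloxy)benzonitrile | N#Cc1ccc(O[Si](C(C)C)(C(C)C)C(C)C)c(O[Si](C(C)C)(C(C)C)C(C)C)c1 | intermediate
13 | phloroglucinol | Oc1cc(O)cc(O)c1 | starting material
14 | [3,4-bis(triisopropylsilyloxy)phenyl](2,4,6-trihydroxyphenyl)methaniminium chloride | [NH2+]=C(c1ccc(O[Si](C(C)C)(C(C)C)C(C)C)c(O[Si](C(C)C)(C(C)C)C(C)C)c1)c1c(O)cc(O)cc1O.[Cl-] | intermediate
15 | [3,4-bis(triisopropylsilyloxy)phenyl](2,4,6-trihydroxyphenyl)methanone | O=C(c1ccc(O[Si](C(C)C)(C(C)C)C(C)C)c(O[Si](C(C)C)(C(C)C)C(C)C)c1)c1c(O)cc(O)cc1O | intermediate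
16 | (2S)-5-methyl-2-(prop-1-en-2-yl)hex-4-en-1-yl trifluoromethanesulfonate | CC(C)=CC[C@H](COS(=O)(=O)C(F)(F)F)C(C)=C | intermediate
17 | [3,4-bis(triisopropylsilyloxy)phenyl]{2,4,6-trihydroxy-3-[(2R)-5-methyl-2-(prop-1-en-2-yl)hex-4-en-1-yl]phenyl}methanone | O=C(c1ccc(O[Si](C(C)C)(C(C)C)C(C)C)c(O[Si](C(C)C)(C(C)C)C(C)C)c1)c1c(O)cc(O)c(C[C@@H](CC=C(C)C)C(C)=C)c1O | intermediate
18 | [3,4-bis(triisopropylsilyloxy)phenyl][(3R)-5,7-dihydroxy-2,2-dimethyl-3-(3-methylbut-2-en-1-yl)chroman-6-yl]methanone | CC(C)=CC[C@@H]1Cc2c(O)c(C(=O)c3ccc(O[Si](C(C)C)(C(C)C)C(C)C)c(O[Si](C(C)C)(C(C)C)C(C)C)c3)c(O)cc2OC1(C)C | intermediate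
19 | [3,4-bis(triisopropylsilyloxy)phenyl][(3R)-5,7-dihydroxy-8-iodo-2,2-dimethyl-3-(3-methylbut-2-en-1-yl)chroman-6-yl]methanone | CC(C)=CC[C@@H]1Cc2c(O)c(C(=O)c3ccc(O[Si](C(C)C)(C(C)C)C(C)C)c(O[Si](C(C)C)(C(C)C)C(C)C)c3)c(O)c(I)c2OC1(C)C | intermediate
20 | (2S)-5-methyl-2-(prop-1-en-2-yl)hex-5-en-1-yl trifluoromethanesulfonate | C=C(C)CC[C@H](COS(=O)(=O)C(F)(F)F)C(C)=C | intermediate
21 | (3R,4aS)-6-[3,4-bis(triisopropylsilyloxy)benzoyl]-7-hydroxy-8-iodo-2,2-dimethyl-3-(3-methylbut-2-en-1-yl)-4a-[(2R)-5-methyl-2-(prop-1-en-2-yl)hex-5-en-1-yl]-3,4-dihydro-2H-chromen-5(4aH)-one | CC(C)=CC[C@@H]1C[C@]2(C[C@@H](CCC(C)=C)C(C)=C)C(=O)C(C(=O)c3ccc(O[Si](C(C)C)(C(C)C)C(C)C)c(O[Si](C(C)C)(C(C)C)C(C)C)c3)=C(O)C(I)=C2OC1(C)C | intermediate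
22 | tributyl(3-methylbut-2-en-1-yl)stannane | CC(C)=CC[Sn](CCCC)(CCCC)CCCC | starting material
23 | (3R,4aS)-6-[3,4-bis(triisopropylsilyloxy)benzoyl]-7-hydroxy-2,2-dimethyl-3,8-bis(3-methylbut-2-en-1-yl)-4a-[(2R)-5-methyl-2-(prop-1-en-2-yl)hex-5-en-1-yl]-3,4-dihydro-2H-chromen-5(4aH)-one | CC(C)=CC[C@@H]1C[C@]2(C[C@@H](CCC(C)=C)C(C)=C)C(=O)C(C(=O)c3ccc(O[Si](C(C)C)(C(C)C)C(C)C)c(O[Si](C(C)C)(C(C)C)C(C)C)c3)=C(O)C(CC=C(C)C)=C2OC1(C)C | intermediate
24 | 7-O-trimethylsilyl ether of 23 | CC(C)=CC[C@@H]1C[C@]2(C[C@@H](CCC(C)=C)C(C)=C)C(=O)C(C(=O)c3ccc(O[Si](C(C)C)(C(C)C)C(C)C)c(O[Si](C(C)C)(C(C)C)C(C)C)c3)=C(O[Si](C)(C)C)C(CC=C(C)C)=C2OC1(C)C | intermediate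
25 | 4-O-trimethylsilyl ether of 26 | C=C(C)CC[C@H](C[C@@]12C[C@@H](CC=C(C)C)C(C)(C)[C@@](CC=C(C)C)(C(=O)C(C(=O)c3ccc(O[Si](C(C)C)(C(C)C)C(C)C)c(O[Si](C(C)C)(C(C)C)C(C)C)c3)=C1O[Si](C)(C)C)C2=O)C(=C)C | intermediate
26 | (1R,5R,7R)-3-[3,4-bis(triisopropylsilyloxy)benzoyl]-4-hydroxy-8,8-dimethyl-1,7-bis(3-methylbut-2-en-1-yl)-5-[(2R)-5-methyl-2-(prop-1-en-2-yl)hex-5-en-1-yl]bicyclo[3.3.1]non-3-ene-2,9-dione | C=C(C)CC[C@H](C[C@@]12C[C@@H](CC=C(C)C)C(C)(C)[C@@](CC=C(C)C)(C(=O)C(C(=O)c3ccc(O[Si](C(C)C)(C(C)C)C(C)C)c(O[Si](C(C)C)(C(C)C)C(C)C)c3)=C1O)C2=O)C(=C)C | intermediate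
27 | (1R,5R,7R)-3-(3,4-dihydroxybenzoyl)-4-hydroxy-8,8-dimethyl-1,7-bis(3-methylbut-2-en-1-yl)-5-[(2R)-5-methyl-2-(prop-1-en-2-yl)hex-5-en-1-yl]bicyclo[3.3.1]non-3-ene-2,9-dione | C=C(C)CC[C@H](C[C@@]12C[C@@H](CC=C(C)C)C(C)(C)[C@@](CC=C(C)C)(C(=O)C(C(=O)c3ccc(O)c(O)c3)=C1O)C2=O)C(=C)C | target

## Step count and risks

Total step count: 13. Longest linear sequence: 9 steps (steps 1, 2, 3, 8, 9, 10, 11, 12, 13).

**Step 12 (most likely to fail).** The tertiary cation must bond to a fully substituted carbon through a boat-like closure, and elimination to the isopropenyl compound could win. A protic acid cannot rescue that, because the lower side chain would then cyclize instead. Fallback, from 21 back to 26: make the bond one substitution level lower and add the prenyl group afterwards. Deiodination of 21 (Pd(PPh3)4, Bu3SnH) gives the 8-unsubstituted pyranodienone F6. The same silyl triflate O→C shift then joins the cation to a CH carbon and gives the bridgehead-unsubstituted trione F7. Double deprotonation of F7 (lithium 2,2,6,6-tetramethylpiperidide, THF, −78 °C; enolate first, then the bridgehead between two carbonyl groups) and alkylation with 4 returns to 26.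

**Step 10.** This is an SN2 reaction of a β-branched triflate at a fully substituted ring carbon; O-alkylation or triflate elimination may dominate. Fallback, from 19 back to 21: replace the SN2 step by a dearomative Michael addition. The enone 6-methyl-3-methylidenehept-6-en-2-one F4 is made from ethyl acetoacetate and 8 by alkylation and decarboxylative Mannich methylenation. The dilithium salt of 19 adds to F4 at C4a under the same pyran control and gives the methyl ketone F5. The centre next to the ketone forms as a mixture; the (R)-epimer is separated and the other is recycled by base epimerization. Wittig methylenation (Ph3P=CH2) of the only unconjugated ketone then leads to 21.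

**Step 8.** The triflate may alkylate oxygen, or the acid may close the pyran onto the ortho hydroxyl. Fallback, from 6 and 15 back to 18: an anionic annulation in which only the ionized para oxygen can close the ring. Chemoselective Mukaiyama hydration of the 1,1-disubstituted alkene of 6 (Co(acac)2, PhSiH3, O2) gives the diol (2R)-2-(2-hydroxypropan-2-yl)-5-methylhex-4-en-1-ol F1. F1 is converted (1,1′-sulfonyldiimidazole, NaH) into the cyclic sulfate (5R)-4,4-dimethyl-5-(3-methylbut-2-en-1-yl)-1,3,2-dioxathiane 2,2-dioxide F2. The dilithium salt of 15 opens F2 at the primary carbon to the lithium tertiary sulfate monoester F3. At pH 8–9 (NaHCO3, aqueous MeCN, 40 °C) the para phenoxide displaces sulfate by SN1 to give 18.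

Further compounds
F1 | step 8 | (2R)-2-(2-hydroxypropan-2-yl)-5-methylhex-4-en-1-ol | CC(C)=CC[C@H](CO)C(C)(C)O
F2 | step 8 | (5R)-4,4-dimethyl-5-(3-methylbut-2-en-1-yl)-1,3,2-dioxathiane 2,2-dioxide | CC(C)=CC[C@@H]1COS(=O)(=O)OC1(C)C
F3 | step 8 | lithium (R)-configured tertiary sulfate monoester of the C-alkylated benzophenone | [Li+].[O-]S(=O)(=O)OC(C)(C)[C@H](CC=C(C)C)Cc1c(O)cc(O)c(C(=O)c2ccc(O[Si](C(C)C)(C(C)C)C(C)C)c(O[Si](C(C)C)(C(C)C)C(C)C)c2)c1O
F4 | step 10 | 6-methyl-3-methylidenehept-6-en-2-one | C=C(CCC(C)=C)C(C)=O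
F5 | step 10 | (3R,4aR)-4a-[(2R)-2-acetyl-5-methylhex-5-en-1-yl]-6-[3,4-bis(triisopropylsilyloxy)benzoyl]-7-hydroxy-8-iodo-2,2-dimethyl-3-(3-methylbut-2-en-1-yl)-3,4-dihydro-2H-chromen-5(4aH)-one | CC(C)=CC[C@@H]1C[C@]2(C[C@@H](CCC(C)=C)C(C)=O)C(=O)C(C(=O)c3ccc(O[Si](C(C)C)(C(C)C)C(C)C)c(O[Si](C(C)C)(C(C)C)C(C)C)c3)=C(O)C(I)=C2OC1(C)C
F6 | step 12 | (3R,4aS)-6-[3,4-bis(triisopropylsilyloxy)benzoyl]-7-hydroxy-2,2-dimethyl-3-(3-methylbut-2-en-1-yl)-4a-[(2R)-5-methyl-2-(prop-1-en-2-yl)hex-5-en-1-yl]-3,4-dihydro-2H-chromen-5(4aH)-one | CC(C)=CC[C@@H]1C[C@]2(C[C@@H](CCC(C)=C)C(C)=C)C(=O)C(C(=O)c3ccc(O[Si](C(C)C)(C(C)C)C(C)C)c(O[Si](C(C)C)(C(C)C)C(C)C)c3)=C(O)C=C2OC1(C)C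
F7 | step 12 | (1R,5R,7R)-3-[3,4-bis(triisopropylsilyloxy)benzoyl]-4-hydroxy-8,8-dimethyl-7-(3-methylbut-2-en-1-yl)-5-[(2R)-5-methyl-2-(prop-1-en-2-yl)hex-5-en-1-yl]bicyclo[3.3.1]non-3-ene-2,9-dione | C=C(C)CC[C@H](C[C@@]12C[C@@H](CC=C(C)C)C(C)(C)[C@@H](C(=O)C(C(=O)c3ccc(O[Si](C(C)C)(C(C)C)C(C)C)c(O[Si](C(C)C)(C(C)C)C(C)C)c3)=C1O)C2=O)C(=C)C
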